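(All runs are calculated from invented constants, and the scatter is random.)

**The pitfall.** The charges of this flask suggest 50.0% of mono adduct, but that figure is a ceiling and not a yield.

| setting | elm | cedar | maple | flask |
|---|---|---|---|---|
| substrate | 6 mM | 9 mM | 12 mM | 12 mM |
| coupling partner | 6 mM | 6 mM | 3 mM | 6.00 mM |
| remark | run made earlier | run made earlier | run made earlier |  |
| time |  |  |  | 8.0 h |

| run | time / h | mono adduct / % | substrate / % |
|---|---|---|---|
| elm | 1.50 | 90.3 | 3.6 |
| elm | 3.00 | 86.8 | 1.5 |
| elm | 5.00 | 81.2 | 2.2 |
| elm | 6.00 | 76.7 | 0.4 |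
| elm | 8.00 | 71.0 | 2.2 |
| elm | 10.0 | 65.0 | 0 |
| cedar | 1.50 | 61.4 | 33.6 |
| cedar | 3.00 | 60.4 | 34.1 |
| cedar | 5.00 | 53.7 | 33.7 |
| cedar | 6.00 | 52.0 | 33.4 |
| cedar | 8.00 | 48.1 | 32.8 |
| cedar | 10.0 | 43.0 | 34.5 |
| maple | 2.00 | 22.6 | 76.5 |
| maple | 4.00 | 20.9 | 74.4 |
| maple | 6.00 | 20.0 | 75.3 |
| maple | 8.00 | 16.5 | 74.4 |
| maple | 10.0 | 16.3 | 76.5 |

(readings scatter by 1 percentage point)

1. equivalents of coupling partner to substrate, everything else as given, that leave most mono adduct at 8.0 h
2. the amount of mono adduct then, in percent of the substrate charged
3. the amount of mono adduct with the amounts as given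

- the numbers in the tables scatter by 1 percentage point (one standard deviation)

**Main step.** I start with the coupling step by itself. In the cedar run, substrate reads 33.6% at 1.50 h, and the excess charged is 33.3%. So substrate and coupling partner react one to one, and the partner is the limiting reagent. By this step the flask reaches its ceiling.

**Slow loss.** Next I add what the tables show later: mono adduct falls while substrate stays flat. I name the loss constant 0.0387 h⁻¹: the logarithm of the ratio of the first to the last elm reading of mono adduct, per hour between them. Cedar, read the same way, gives 0.0419 h⁻¹, close to it. Over 8.0 h a first-order loss keeps 73.4%, so my first answer for the flask is 36.7%.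

**Going round.** That answer assumes the ceiling stood at the start, so I put the constant back in. Carried back to the start, cedar's first reading becomes 65.1% against its ceiling of 66.7%, a capture of 97.6%. The flask then comes to 35.8%. None of the three runs charges partner above substrate, so I commit to one equivalent, with 71.6%.

**Forecast.** The forecast gives 35.8%, and 71% at 1.03 equiv, on the ground: “Mono adduct then falls in all three runs with about the same first-order constant”.

**Result.** The flask gives 35.5%, and the best recipe gives 71.0% at 1.01 equiv.

    coupling partner + mono adduct ⇌ bis adduct (K = 62.0 M⁻¹, k = 0.0420 M⁻¹ s⁻¹)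
    substrate + coupling partner → mono adduct (k = 0.990 M⁻¹ s⁻¹)
    mono adduct → over-reaction product (k = 1.20 × 10⁻⁵ s⁻¹)

**Further flask.** At 8.00 h the flask holds 14.5% of over-reaction product beside 50.0% of substrate. A neighbour flask with 48 mM of substrate has a ceiling of 12.5%, capture and keep make that 8.95%, and the neighbour holds 8.85%.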